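**Retrosynthetic overview**

1. Germacrane numbering is used: ring C1–C10, methyls C14 on C10 and C15 on C4, lactone O6–C12(=O)–C11(=C13)–C7. Late disconnections are the C8 ester (Yamaguchi, with (R)-3-methyl-4-(stearoyloxy)butanoic acid), the C11=C13 methylene (Mannich/elimination) and the lactone C6–O bond (Mitsunobu closure with inversion).
2. Enabling feature: the ten-membered ring contains the 1,5-diene C10=C1–C2–C3–C4=C5 with one ring-cis alkene (C1=C10, Z) and one ring-trans alkene (C4=C5, E). A retro-Cope across C2–C3 maps this pair onto a cis-1-vinyl-2-isopropenylcyclohexane in which C5–C10 is a temporary ring bond.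
3. Key step: anionic oxy-Cope ring expansion of the six-membered ring (C5–C10) to the ten-membered ring, with triflation of the enolate in the same flask. C10 is carried at the ketone oxidation level and is later exchanged for the C14 methyl. A temporary trans-fused acetal ring (O6–C12–C11–C7, C6 epimeric to the target) locks the one chair that gives 1(10)Z,4E.
4. The cyclohexane comes from (−)-quinic acid: enone, Luche reduction, Johnson–Claisen (C7–C11), epoxide-to-allylic-alcohol transposition (O6), directed epoxidation and trans-diaxial isopropenyl opening (C5), vinyl addition (C10).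
5. Ring order: six-membered carbocycle (chiral pool), five-membered acetal lock, ten-membered ring (key step), then the γ-lactone re-closed with inversion at C6.

Key step: step 17

Remark: the lactol and methyl-acetal carbon C12 and the α-carbon of the two Mannich intermediates are expected as epimer mixtures; they are written without a descriptor because later steps erase them.

**Route**

Step 1
Reactants: 1 (−)-quinic acid
Product: 2 3,4-O-isopropylidenequinic acid 1,5-lactone
Conditions: Me2C(OMe)2, TsOH·H2O (cat.), acetone, reflux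
Reagents that add atoms: 2,2-dimethoxypropane, COC(C)(C)OC
Why: Acid-catalysed acetonide formation on the cis-3,4-diol with lactonisation of the carboxyl onto the cis 5-hydroxyl (transketalisation/lactonisation) should protect and differentiate all four hydroxyls without creating a stereocentre.

Step 2
Reactants: 2 3,4-O-isopropylidenequinic acid 1,5-lactone
Product: 3 acetonide triol (1-hydroxymethyl-1,5-diol)
Conditions: NaBH4, EtOH, 0 °C → rt
Reagents that add atoms: none
Why: Borohydride reduction of the strained bicyclic lactone should give the 1-(hydroxymethyl)-1-ol needed for glycol cleavage.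

Step 3
Reactants: 3 acetonide triol
Product: 4 3-hydroxy-4,5-(isopropylidenedioxy)cyclohexan-1-one
Conditions: NaIO4, pH 7 phosphate buffer, 0 °C → rt
Reagents that add atoms: none
Why: Malaprade glycol cleavage should excise the hydroxymethyl carbon and leave the ring ketone.

Step 4
Reactants: 4 3-hydroxy-4,5-(isopropylidenedioxy)cyclohexan-1-one
Product: 6 (4S,5R)-4,5-(isopropylidenedioxy)cyclohex-2-en-1-one, via mesylate 5 (not isolated)
Conditions: MsCl, Et3N, CH2Cl2, 0 °C → rt
Reagents that add atoms: none
Why: Mesylation of the β-hydroxyl followed by E1cB elimination should give the enone.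

Step 5
Reactants: 6 (4S,5R)-4,5-(isopropylidenedioxy)cyclohex-2-en-1-one
Product: 7 (1S,4S,5R)-4,5-(isopropylidenedioxy)cyclohex-2-en-1-ol
Conditions: NaBH4, CeCl3·7H2O, MeOH, −78 °C
Reagents that add atoms: none
Why: Luche 1,2-reduction, in which hydride should add anti to the γ-alkoxy (acetonide) face and so set the carbinol cis to the acetonide.

Step 6
Reactants: 7 (1S,4S,5R)-4,5-(isopropylidenedioxy)cyclohex-2-en-1-ol
Product: 9 Claisen ester (ethyl acetate arm on C7 cis to the 8,9-acetonide; C5=C6 alkene), via ketene acetal 8 (not isolated)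
Conditions: MeC(OEt)3, EtCO2H (cat.), xylene, 140 °C, ethanol distilled off
Reagents that add atoms: triethyl orthoacetate, CC(OCC)(OCC)OCC
Why: Johnson–Claisen rearrangement, whose suprafacial [3,3] shift transfers the carbinol configuration to C7 and places the C11–C12 arm cis to O8 and O9.

Step 7
Reactants: 9 Claisen ester
Product: 10 5,6-epoxide (oxirane anti to the arm and the acetonide)
Conditions: mCPBA, NaHCO3, CH2Cl2, 0 °C
Reagents that add atoms: mCPBA, OOC(=O)c1cccc(Cl)c1
Why: Prilezhaev epoxidation from the face opposite to the allylic acetate arm and the acetonide should place the future O6 anti to C11.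

Step 8
Reactants: 10 5,6-epoxide
Product: 13 allylic alcohol ester (C6–OH anti to the arm; C5=C10 alkene), via selenide 11 (not isolated), via selenoxide 12 (not isolated)
Conditions: (PhSe)2, NaBH4, EtOH, rt → 60 °C; then H2O2 (30%), THF, 0 °C → rt
Reagents that add atoms: none
Why: SN2 opening of the epoxide by selenolate at C5 (remote from the branched C7) and selenoxide syn-elimination away from the carbinol (epoxide-to-allylic-alcohol transposition) should keep the epoxide oxygen on C6 and move the alkene to C5=C10.

Step 9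
Reactants: 13 allylic alcohol ester
Product: 14 trans-fused lactol
Conditions: i-Bu2AlH, CH2Cl2, −78 °C
Reagents that add atoms: none
Why: Partial reduction of the ester to the aldehyde level, which the 6-hydroxyl should capture as the trans-fused five-membered lactol (any lactone formed in step 8 converges on the same product).

Step 10
Reactants: 14 trans-fused lactol
Product: 15 trans-fused methyl acetal 8,9-diol
Conditions: CSA (cat.), MeOH, rt; then solvent exchange to CH2Cl2 with CSA (cat.)
Reagents that add atoms: methanol, CO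
Why: Acid-catalysed acetalisation should fix the trans-fused bicyclic methyl acetal, and the water released hydrolyses the acetonide in the same operation.

Step 11
Reactants: 15 methyl acetal 8,9-diol
Product: 16 5,10-epoxy diol (oxirane syn to O8 and O9)
Conditions: VO(acac)2 (cat.), t-BuOOH, CH2Cl2, 0 °C → rt
Reagents that add atoms: tert-butyl hydroperoxide, CC(C)(C)OO
Why: Hydroxyl-directed vanadium-catalysed epoxidation should deliver oxygen syn to the allylic 9-hydroxyl and the axial homoallylic 8-hydroxyl, that is, to the face opposite to O6.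

Step 12
Reactants: 16 5,10-epoxy diol
Product: 17 9-O-(2-naphthylmethyl) ether
Conditions: Ph2BOCH2CH2NH2 (cat.), Ag2O, 2-(bromomethyl)naphthalene, MeCN, 40 °C
Reagents that add atoms: 2-(bromomethyl)naphthalene, BrCc1ccc2ccccc2c1
Why: Borinic-acid-catalysed regioselective Williamson alkylation of a cis-diol at its equatorial oxygen should select O9, because the trans-fused acetal holds O8 axial.

Step 13
Reactants: 17 9-O-NAP ether
Product: 18 8-O-PMB 9-O-NAP epoxide
Conditions: NaH, 4-MeOC6H4CH2Cl, Bu4NI (cat.), DMF, 0 °C → rt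
Reagents that add atoms: 4-methoxybenzyl chloride, COc1ccc(CCl)cc1
Why: Williamson etherification of the remaining axial 8-hydroxyl, which cannot reach the epoxide intramolecularly.

Step 14
Reactants: 18 8-O-PMB 9-O-NAP epoxide
Product: 19 5-isopropenyl-10-ol (isopropenyl axial and cis to O6; 10-OH axial)
Conditions: CH2=C(CH3)MgBr, CuI (cat.), THF, −30 → 0 °C
Reagents that add atoms: isopropenylmagnesium bromide, CC(=C)[Mg]Br
Why: Copper-catalysed Grignard opening of the epoxide under Fürst–Plattner control, where only attack at C5 is trans-diaxial in the chair fixed by the trans-fused acetal, so C5 is set by inversion.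

Step 15
Reactants: 19 5-isopropenyl-10-ol
Product: 20 C10 ketone
Conditions: Dess–Martin periodinane, NaHCO3, CH2Cl2, 0 °C → rt
Reagents that add atoms: none
Why: Buffered Dess–Martin oxidation should give the ketone without epimerising or conjugating the axial α-isopropenyl group.

Step 16
Reactants: 20 C10 ketone
Product: 21 cis-1-vinyl-2-isopropenylcyclohexanol
Conditions: CH2=CHMgBr, CeCl3, THF, −78 °C
Reagents that add atoms: vinylmagnesium bromide, C=C[Mg]Br
Why: Organocerium 1,2-addition (non-basic, no enolisation), in which axial attack is blocked by the syn-axial 8-OPMB group, so the vinyl group should enter equatorially, cis to the isopropenyl group and anti to O9, setting C10.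

Step 17
Reactants: 21 cis-1-vinyl-2-isopropenylcyclohexanol
Product: 24 ten-membered enol triflate (C4=C5 E; C1=C10 ring-cis with OTf trans to C2), via potassium alkoxide 22 (not isolated), via potassium enolate 23 (not isolated)
Conditions: KN(SiMe3)2, 18-crown-6, THF, −78 → 0 °C; then PhNTf2, −78 → 0 °C
Reagents that add atoms: N-phenylbis(trifluoromethanesulfonimide), FC(F)(F)S(=O)(=O)N(c1ccccc1)S(=O)(=O)C(F)(F)F
Why: KN(SiMe3)2 with 18-crown-6 converts 21 into the naked tertiary alkoxide 22, whose charge-accelerated [3,3]-sigmatropic shift (anionic oxy-Cope) breaks the temporary C5–C10 bond and forms C2–C3, and the enolate 23 is O-sulfonylated in the flask before it can equilibrate. The closest known reaction type is the anionic oxy-Cope ring expansion of 1-vinyl-2-alkenylcyclohexanols to cyclodeca-1,5-dienones with trapping of the enolate as its triflate. The ten-membered ring is closed not by an end-to-end cyclisation but by a concerted four-atom ring expansion of the six-membered ring through a chair-like six-centre transition state. No stereocentre is created and C6–C9 are spectators; the two alkene geometries follow from the chair, because the trans-fused acetal ring cannot flip and therefore holds the isopropenyl group axial and the vinyl group equatorial, which puts C6 pseudo-equatorial (C4=C5 E) and C9 pseudo-axial with the oxyanion pseudo-equatorial (C1=C10 ring-cis). The step needs this chair over the other chair or a boat, and it needs the enolate on the C1 side only; the conformational lock secures the first and the regiospecific generation of the enolate at low temperature secures the second. The C10 oxygen is a temporary activating group that step 18 replaces by the C14 methyl.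

Step 18
Reactants: 24 ten-membered enol triflate
Product: 25 (1(10)Z,4E)-diene methyl acetal
Conditions: Fe(acac)3 (cat.), MeMgBr, THF/NMP, −30 °C
Reagents that add atoms: methylmagnesium bromide, C[Mg]Br
Why: Iron-catalysed Kumada-type cross-coupling of the alkenyl triflate should install C14 with retention of the alkene geometry.

Step 19
Reactants: 25 diene methyl acetal
Product: 26 ten-membered lactol
Conditions: PPTS, acetone/H2O, 40 °C
Reagents that add atoms: water, O
Why: Mild acid hydrolysis of the methyl acetal should release the lactol under conditions gentle enough for the 1,5-diene.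

Step 20
Reactants: 26 ten-membered lactol
Product: 27 trans-fused 6-epi lactone
Conditions: TEMPO (cat.), PhI(OAc)2, CH2Cl2, rt
Reagents that add atoms: none
Why: Oxoammonium-mediated oxidation of the lactol should give the γ-lactone without touching the alkenes or the benzylic ethers.

Step 21
Reactants: 27 trans-fused 6-epi lactone
Product: 28 6-epi γ-hydroxy acid
Conditions: LiOH, THF/H2O, 0 °C → rt; then pH 5 phosphate buffer, 0 °C, rapid extraction, used at once
Reagents that add atoms: lithium hydroxide, [Li+].[OH-]
Why: Saponification should open the strained trans-lactone to the free allylic alcohol and carboxylic acid needed for the invertive closure.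

Step 22
Reactants: 28 6-epi γ-hydroxy acid
Product: 29 cis-fused lactone (C6 now as in the target)
Conditions: PPh3, DIAD, THF, 0 °C, high dilution
Reagents that add atoms: none
Why: Mitsunobu lactonisation, in which the carboxylate displaces the activated allylic oxyphosphonium at C6 in a 5-exo-tet SN2 closure with inversion, should give the cis-fused lactone.

Step 23
Reactants: 29 cis-fused lactone
Product: 32 α-methylene lactone, via Mannich base 30 (not isolated), via methiodide 31 (not isolated)
Conditions: LiN(i-Pr)2, THF, −78 °C; CH2=NMe2+ I−, −78 → 0 °C; then MeI, MeOH, rt; then NaHCO3 (aq), CH2Cl2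
Reagents that add atoms: Eschenmoser's salt, C=[N+](C)C.[I-]
Why: Mannich aminomethylation of the lactone enolate, quaternisation and Hofmann-type β-elimination should install the exocyclic methylene C13.

Step 24
Reactants: 32 α-methylene lactone
Product: 33 8-hydroxy 9-O-NAP germacranolide
Conditions: (NH4)2Ce(NO3)6, MeCN/H2O, 0 °C
Reagents that add atoms: none
Why: Single-electron oxidative cleavage of the electron-rich PMB ether should free O8 while the less electron-rich NAP ether on O9 survives.

Step 25
Reactants: 34 (S)-4-benzyl-3-propionyloxazolidin-2-one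
Product: 36 (S)-4-benzyl-3-[(R)-2-methylpent-4-enoyl]oxazolidin-2-one, via sodium enolate 35 (not isolated)
Conditions: NaN(SiMe3)2, THF, −78 °C; allyl iodide, −78 → −40 °C
Reagents that add atoms: allyl iodide, C=CCI
Why: Evans asymmetric alkylation, in which the chelated (Z)-enolate is allylated on the face opposite to the benzyl group, should set the (R) methyl-bearing centre.

Step 26
Reactants: 36 allylated imide
Product: 37 (R)-2-methylpent-4-en-1-ol
Conditions: LiBH4, Et2O, H2O (1 equiv), 0 °C
Reagents that add atoms: none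
Why: Reductive cleavage of the imide should release the primary alcohol without touching the stereocentre and return the auxiliary.

Step 27
Reactants: 37 (R)-2-methylpent-4-en-1-ol; 38 stearoyl chloride
Product: 39 (R)-2-methylpent-4-en-1-yl stearate
Conditions: pyridine, DMAP (cat.), CH2Cl2, 0 °C → rt
Reagents that add atoms: none
Why: O-acylation of the primary alcohol by the acid chloride under nucleophilic catalysis.

Step 28
Reactants: 39 (R)-2-methylpent-4-en-1-yl stearate
Product: 40 (R)-3-methyl-4-(stearoyloxy)butanoic acid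
Conditions: RuCl3·xH2O (cat.), NaIO4, CCl4/MeCN/H2O, rt
Reagents that add atoms: sodium periodate, [Na+].[O-]I(=O)(=O)=O; water, O
Why: Ruthenium tetroxide oxidative cleavage of the terminal alkene should give the acid shorter by one carbon, with the ester inert and the stereocentre untouched.

Step 29
Reactants: 33 8-hydroxy 9-O-NAP germacranolide; 40 (R)-3-methyl-4-(stearoyloxy)butanoic acid
Product: 42 9-O-NAP ether of the target, via mixed anhydride 41 (not isolated)
Conditions: 2,4,6-Cl3C6H2COCl, Et3N, THF, rt; then 33, DMAP, toluene, rt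
Reagents that add atoms: none
Why: Yamaguchi esterification should acylate the hindered secondary 8-hydroxyl, the only free hydroxyl in 33.

Step 30
Reactants: 42 9-O-NAP ether of the target
Product: 43 CNP0114940.1 (target)
Conditions: DDQ, CH2Cl2/pH 7 phosphate buffer, rt
Reagents that add atoms: none
Why: Oxidative cleavage of the 2-naphthylmethyl ether under neutral conditions should free the 9-hydroxyl without acyl migration or attack on the α-methylene lactone.

**Compound list**

1 | (−)-quinic acid, (1S,3R,4S,5R)-1,3,4,5-tetrahydroxycyclohexane-1-carboxylic acid | C1[C@H]([C@H]([C@@H](C[C@@]1(C(=O)O)O)O)O)O | starting material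
2 | 3,4-O-isopropylidenequinic acid 1,5-lactone | O[C@@]12C[C@H]3OC(C)(C)O[C@H]3[C@@H](C1)OC2=O | intermediate
3 | 1-(hydroxymethyl)-3,4-O-isopropylidenecyclohexane-1,3,4,5-tetrol (quinic acid numbering) | OC[C@]1(O)C[C@H]2OC(C)(C)O[C@H]2[C@H](O)C1 | intermediate
4 | 3-hydroxy-4,5-(isopropylidenedioxy)cyclohexan-1-one, hydroxyl trans to the acetonide | O=C1C[C@H]2OC(C)(C)O[C@H]2[C@H](O)C1 | intermediate
5 | 3-O-mesylate of 4 | O=C1C[C@H]2OC(C)(C)O[C@H]2[C@H](OS(C)(=O)=O)C1 | intermediate (not isolated)
6 | (4S,5R)-4,5-(isopropylidenedioxy)cyclohex-2-en-1-one | O=C1C=C[C@@H]2OC(C)(C)O[C@@H]2C1 | intermediate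
7 | (1S,4S,5R)-4,5-(isopropylidenedioxy)cyclohex-2-en-1-ol, hydroxyl cis to the acetonide | O[C@@H]1C=C[C@@H]2OC(C)(C)O[C@@H]2C1 | intermediate
8 | O-(1-ethoxyvinyl) ether of 7 (ketene acetal) | C=C(OCC)O[C@@H]1C=C[C@@H]2OC(C)(C)O[C@@H]2C1 | intermediate (not isolated)
9 | ethyl 2-[5,6-(isopropylidenedioxy)cyclohex-2-en-1-yl]acetate, acetate arm cis to the acetonide (germacrane atoms: C5=C6, C7 arm, O8/O9 acetonide, C10H2) | C1=C[C@H](CC(=O)OCC)[C@@H]2OC(C)(C)O[C@@H]2C1 | intermediate
10 | 5,6-epoxide of 9, oxirane anti to arm and acetonide | C1[C@H]2O[C@H]2[C@H](CC(=O)OCC)[C@@H]2OC(C)(C)O[C@@H]21 | intermediate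
11 | 5-phenylseleno-6-hydroxy ester (trans-diaxial opening product) | C1[C@H]([Se]c2ccccc2)[C@@H](O)[C@H](CC(=O)OCC)[C@@H]2OC(C)(C)O[C@@H]21 | intermediate (not isolated)
12 | selenoxide of 11 | C1[C@H]([Se](=O)c2ccccc2)[C@@H](O)[C@H](CC(=O)OCC)[C@@H]2OC(C)(C)O[C@@H]21 | intermediate (not isolated)
13 | allylic alcohol ester: C5=C10 alkene, C6–OH anti to the C7 acetate arm, 8,9-acetonide | C1=C[C@@H](O)[C@H](CC(=O)OCC)[C@@H]2OC(C)(C)O[C@H]12 | intermediate
14 | trans-fused lactol (O6–C12(OH)–C11–C7), 8,9-acetonide, C5=C10 alkene | C1=C[C@H]2OC(O)C[C@@H]2[C@@H]3OC(C)(C)O[C@H]13 | intermediate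
15 | trans-fused methyl acetal, free cis-8,9-diol, C5=C10 alkene | C1=C[C@H]2OC(OC)C[C@@H]2[C@H](O)[C@@H]1O | intermediate
16 | 5,10-epoxide of 15, oxirane cis to O8 and O9 | O1[C@@H]2[C@H]1[C@H]3OC(OC)C[C@@H]3[C@H](O)[C@@H]2O | intermediate
17 | 9-O-(2-naphthylmethyl) ether of 16 | O1[C@@H]2[C@H]1[C@H]3OC(OC)C[C@@H]3[C@H](O)[C@@H]2OCc1ccc2ccccc2c1 | intermediate
18 | 8-O-(4-methoxybenzyl) 9-O-(2-naphthylmethyl) epoxide | O1[C@@H]2[C@H]1[C@H]3OC(OC)C[C@@H]3[C@H](OCc1ccc(OC)cc1)[C@@H]2OCc1ccc2ccccc2c1 | intermediate
19 | 5-isopropenylcyclohexan-10-ol: isopropenyl axial and cis to O6, 10-OH axial and cis to O9, trans-fused methyl acetal, 8-OPMB, 9-ONAP | CC(=C)[C@H]1[C@H]2OC(OC)C[C@@H]2[C@H](OCc2ccc(OC)cc2)[C@H](OCc2ccc3ccccc3c2)[C@@H]1O | intermediate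
20 | C10 ketone of 19 | CC(=C)[C@H]1[C@H]2OC(OC)C[C@@H]2[C@H](OCc2ccc(OC)cc2)[C@H](OCc2ccc3ccccc3c2)C1=O | intermediate
21 | 10-vinyl carbinol: vinyl equatorial and cis to the isopropenyl group, 10-OH axial | CC(=C)[C@H]1[C@H]2OC(OC)C[C@@H]2[C@H](OCc2ccc(OC)cc2)[C@H](OCc2ccc3ccccc3c2)[C@@]1(O)C=C | intermediate
22 | potassium alkoxide of 21 | CC(=C)[C@H]1[C@H]2OC(OC)C[C@@H]2[C@H](OCc2ccc(OC)cc2)[C@H](OCc2ccc3ccccc3c2)[C@@]1([O-])C=C.[K+] | intermediate (not isolated)
23 | ten-membered potassium enolate (C4=C5 E; enolate C1=C10 with O trans to C2) | C1C(OC)O[C@@H]2/C=C(\C)CC/C=C(/[O-])[C@@H](OCc3ccc4ccccc4c3)[C@@H](OCc3ccc(OC)cc3)[C@@H]12.[K+] | intermediate (not isolated)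
24 | ten-membered enol triflate (C10–OTf trans to C2; C4=C5 E), trans-fused 6,12-methyl acetal, 8-OPMB, 9-ONAP | C1C(OC)O[C@@H]2/C=C(\C)CC/C=C(/OS(=O)(=O)C(F)(F)F)[C@@H](OCc3ccc4ccccc4c3)[C@@H](OCc3ccc(OC)cc3)[C@@H]12 | intermediate
25 | (1(10)Z,4E)-germacradiene with trans-fused 6,12-methyl acetal, 8-OPMB, 9-ONAP | C1C(OC)O[C@@H]2/C=C(\C)CC/C=C(/C)[C@@H](OCc3ccc4ccccc4c3)[C@@H](OCc3ccc(OC)cc3)[C@@H]12 | intermediate
26 | corresponding lactol | C1C(O)O[C@@H]2/C=C(\C)CC/C=C(/C)[C@@H](OCc3ccc4ccccc4c3)[C@@H](OCc3ccc(OC)cc3)[C@@H]12 | intermediate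
27 | trans-fused 6-epi-12,6-lactone | C1C(=O)O[C@@H]2/C=C(\C)CC/C=C(/C)[C@@H](OCc3ccc4ccccc4c3)[C@@H](OCc3ccc(OC)cc3)[C@@H]12 | intermediate
28 | 6-epi-6-hydroxy-germacradien-12-oic acid (8-OPMB, 9-ONAP) | O[C@@H]1/C=C(\C)CC/C=C(/C)[C@@H](OCc2ccc3ccccc3c2)[C@@H](OCc2ccc(OC)cc2)[C@H]1CC(=O)O | intermediate
29 | cis-fused 12,6-lactone with the target configuration at C6 | C1C(=O)O[C@H]2/C=C(\C)CC/C=C(/C)[C@@H](OCc3ccc4ccccc4c3)[C@@H](OCc3ccc(OC)cc3)[C@@H]12 | intermediate
30 | 11-(dimethylaminomethyl) lactone (Mannich base) | CN(C)CC1C(=O)O[C@H]2/C=C(\C)CC/C=C(/C)[C@@H](OCc3ccc4ccccc4c3)[C@@H](OCc3ccc(OC)cc3)[C@@H]12 | intermediate (not isolated)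
31 | trimethylammonium iodide of 30 | C[N+](C)(C)CC1C(=O)O[C@H]2/C=C(\C)CC/C=C(/C)[C@@H](OCc3ccc4ccccc4c3)[C@@H](OCc3ccc(OC)cc3)[C@@H]12.[I-] | intermediate (not isolated)
32 | α-methylene lactone, 8-OPMB, 9-ONAP | C=C1C(=O)O[C@H]2/C=C(\C)CC/C=C(/C)[C@@H](OCc3ccc4ccccc4c3)[C@@H](OCc3ccc(OC)cc3)[C@@H]12 | intermediate
33 | 8-hydroxy 9-O-NAP α-methylene lactone | C=C1C(=O)O[C@H]2/C=C(\C)CC/C=C(/C)[C@@H](OCc3ccc4ccccc4c3)[C@@H](O)[C@@H]12 | intermediate
34 | (S)-4-benzyl-3-propionyloxazolidin-2-one | CCC(=O)N1[C@@H](Cc2ccccc2)COC1=O | starting material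
35 | sodium (Z)-enolate of 34 | C/C=C(\[O-])N1[C@@H](Cc2ccccc2)COC1=O.[Na+] | intermediate (not isolated)
36 | (S)-4-benzyl-3-[(R)-2-methylpent-4-enoyl]oxazolidin-2-one | C=CC[C@@H](C)C(=O)N1[C@@H](Cc2ccccc2)COC1=O | intermediate
37 | (R)-2-methylpent-4-en-1-ol | C=CC[C@@H](C)CO | intermediate
38 | stearoyl chloride (octadecanoyl chloride) | CCCCCCCCCCCCCCCCCC(=O)Cl | starting material
39 | (R)-2-methylpent-4-en-1-yl stearate | C=CC[C@@H](C)COC(=O)CCCCCCCCCCCCCCCCC | intermediate
40 | (R)-3-methyl-4-(stearoyloxy)butanoic acid | OC(=O)C[C@@H](C)COC(=O)CCCCCCCCCCCCCCCCC | intermediate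
41 | mixed anhydride of 40 with 2,4,6-trichlorobenzoic acid | O=C(OC(=O)c1c(Cl)cc(Cl)cc1Cl)C[C@@H](C)COC(=O)CCCCCCCCCCCCCCCCC | intermediate (not isolated)
42 | 9-O-(2-naphthylmethyl) ether of the target | C=C1C(=O)O[C@H]2/C=C(\C)CC/C=C(/C)[C@@H](OCc3ccc4ccccc4c3)[C@@H](OC(=O)C[C@@H](C)COC(=O)CCCCCCCCCCCCCCCCC)[C@@H]12 | intermediate
43 | CNP0114940.1: (1(10)Z,4E,6S,7S,8S,9R)-9-hydroxy-8-[(R)-3-methyl-4-(stearoyloxy)butanoyloxy]germacra-1(10),4,11(13)-trien-12,6-olide | C=C1C(=O)O[C@H]2/C=C(\C)CC/C=C(/C)[C@@H](O)[C@@H](OC(=O)C[C@@H](C)COC(=O)CCCCCCCCCCCCCCCCC)[C@@H]12 | target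

**Step count and risks**

Total step count: 30. Longest linear sequence: 26 steps (steps 1–24, 29 and 30); the side-chain acid takes 4 steps (25–28).

Steps most likely to fail:

1. Step 17. The only accessible chair places C9 pseudo-axial beside the C4 methyl, so the rearrangement may be slow. The basic alkoxide or enolate could then undergo proton transfer across the carbonyl and β-elimination of the 8-alkoxy group before O-sulfonylation. The fallback is the neutral thermal variant, setting out from 21 and returning at 24. Compound 21 is silylated (Me3SiOTf, 2,6-lutidine, CH2Cl2) to the trimethylsilyl ether F1. This is heated (o-dichlorobenzene, sealed base-washed tube, about 200–220 °C) so that the siloxy-Cope ring expansion through the same locked chair gives the ten-membered trimethylsilyl enol ether F2. F2 is cleaved with MeLi (THF, 0 °C) to the lithium enolate and triflated with PhNTf2 to give 24.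

2. Step 22. The activated allylic oxyphosphonium may ionise or be attacked in the SN2' sense, so the closure may lose the inversion (trans-lactone or diene), and the free hydroxy acid may relactonise with retention before activation. The fallback inverts C6 by oxidation and reduction, setting out from 28 and returning at 29. Compound 28 is esterified with Me3SiCHN2 (MeOH/toluene) to the methyl ester F3. The allylic alcohol is oxidised with Dess–Martin periodinane to the enone ester F4. Corey–Bakshi–Shibata reduction ((S)-2-methyl-CBS-oxazaborolidine, catecholborane, toluene, −78 °C, alkenyl arm as the large group) should give the 6-epimeric allylic alcohol F5. F5 should lactonise on warming with PPTS in toluene to 29.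

3. Step 14. SN2 attack at C5, which is flanked by the oxygen-bearing C6, may be too slow for the hindered sp2 Grignard reagent, so that base-induced isomerisation of the epoxide to an allylic alcohol competes. The fallback uses a slimmer sp nucleophile followed by carbometalation, setting out from 18 and returning at 19. Compound 18 is opened trans-diaxially with lithium acetylide–ethylenediamine complex (DMSO, rt) to the 5-ethynyl-10-ol F6. Negishi zirconium-catalysed methylalumination (AlMe3, Cp2ZrCl2 (cat.), CH2Cl2, then aqueous quench) turns the terminal alkyne into the isopropenyl group and gives 19.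

Further compounds
F1 | step 17 | trimethylsilyl ether of 21 | CC(=C)[C@H]1[C@H]2OC(OC)C[C@@H]2[C@H](OCc2ccc(OC)cc2)[C@H](OCc2ccc3ccccc3c2)[C@@]1(O[Si](C)(C)C)C=C
F2 | step 17 | ten-membered trimethylsilyl enol ether (OSiMe3 trans to C2; C4=C5 E) | C1C(OC)O[C@@H]2/C=C(\C)CC/C=C(/O[Si](C)(C)C)[C@@H](OCc3ccc4ccccc4c3)[C@@H](OCc3ccc(OC)cc3)[C@@H]12
F3 | step 22 | methyl ester of 28 | O[C@@H]1/C=C(\C)CC/C=C(/C)[C@@H](OCc2ccc3ccccc3c2)[C@@H](OCc2ccc(OC)cc2)[C@H]1CC(=O)OC
F4 | step 22 | C6 enone methyl ester | O=C1/C=C(\C)CC/C=C(/C)[C@@H](OCc2ccc3ccccc3c2)[C@@H](OCc2ccc(OC)cc2)[C@H]1CC(=O)OC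
F5 | step 22 | 6-hydroxy methyl ester with the target configuration at C6 | O[C@H]1/C=C(\C)CC/C=C(/C)[C@@H](OCc2ccc3ccccc3c2)[C@@H](OCc2ccc(OC)cc2)[C@H]1CC(=O)OC
F6 | step 14 | 5-ethynyl-10-ol (ethynyl axial, cis to O6) | C#C[C@H]1[C@H]2OC(OC)C[C@@H]2[C@H](OCc2ccc(OC)cc2)[C@H](OCc2ccc3ccccc3c2)[C@@H]1O
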